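The cyclohexane is cut at the CHBr–CH2 bond. The step exploits the 1,4-relationship across the six-membered ring between the bromine-bearing carbon and the tertiary carbinol carbon: with the CHBr carbon at the ketone level, the carbocycle is the acyl-transfer isomer of a γ-butyrolactone in which the tertiary oxygen acylates that carbon. This lactone, which carries a 2-iodoethyl arm and all three contiguous ring stereocentres (built from (S)-linalool by Z-olefination, asymmetric epoxidation, invertive epoxide opening and trans alkylation), is turned inside out by SmI2: one intramolecular acyl substitution forms the C–C bond, closes the carbocycle and frees ketone and tertiary alcohol. The ketone is then taken to the equatorial bromide.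

Key step: step 10

Assumption: (S)-(+)-linalool of high enantiomeric purity and the L-fructose-derived Shi ketone are taken as commercially available; TBS stands for tert-butyldimethylsilyl.

Step 1
Reactants: 1 (S)-(+)-linalool [(3S)-3,7-dimethylocta-1,6-dien-3-ol]
Product: 2 (3S)-3-(TBSO)-3,7-dimethylocta-1,6-diene
Conditions: t-BuMe2SiOTf, 2,6-lutidine, CH2Cl2, −78 to 0 °C
Reagents that add atoms: tert-butyldimethylsilyl trifluoromethanesulfonate, CC(C)(C)[Si](C)(C)OS(=O)(=O)C(F)(F)F
Why: Silyl ether formation: the silyl triflate with a hindered pyridine base silylates the tertiary allylic alcohol without touching its stereocentre, and the ether later keeps this oxygen from attacking the epoxide.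

Step 2
Reactants: 2 (3S)-3-(TBSO)-3,7-dimethylocta-1,6-diene
Product: 4 (4S)-4-(TBSO)-4-methylhex-5-enal, via secondary ozonide 3 (not isolated)
Conditions: O3 (1.0 equiv), CH2Cl2, −78 °C; then PPh3, −78 °C to rt
Reagents that add atoms: ozone, O=[O+][O-]
Why: Ozonolysis: one equivalent of ozone should cleave the electron-rich trisubstituted alkene much faster than the monosubstituted vinyl group on the quaternary carbon, and phosphine reduction of the ozonide gives the aldehyde.

Step 3
Reactants: 4 (4S)-4-(TBSO)-4-methylhex-5-enal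
Product: 5 (3S,6Z)-3-(TBSO)-7-iodo-3-methylocta-1,6-diene
Conditions: EtPPh3I, n-BuLi, THF, 0 °C; I2, −78 °C; NaN(SiMe3)2, −78 to −20 °C; then 4, −78 °C
Reagents that add atoms: ethyltriphenylphosphonium iodide, CC[P+](c1ccccc1)(c1ccccc1)c1ccccc1.[I-]; iodine, II
Why: Stork–Zhao (Wittig) olefination with the α-iodo ylide formed in the flask should give the (Z)-2-iodoalkene, with iodine cis to the chain, so that the methyl group ends trans to the chain.

Step 4
Reactants: 5 (3S,6Z)-3-(TBSO)-7-iodo-3-methylocta-1,6-diene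
Product: 6 (3S,6Z)-3,9-bis(TBSO)-3,7-dimethylnona-1,6-diene
Conditions: t-BuMe2SiOCH2CH2I, Zn dust, LiCl, THF, 40 °C; then 5, PdCl2[P(t-Bu)2(C6H4-4-NMe2)]2 (2 mol%), TMEDA, THF, rt
Reagents that add atoms: tert-butyl(2-iodoethoxy)dimethylsilane, CC(C)(C)[Si](C)(C)OCCI
Why: Negishi coupling of the alkenyl iodide with the primary alkylzinc iodide formed in the flask proceeds with retention of the alkene geometry (amine additive and bulky phosphine suppress isomerisation), so the oxygenated two-carbon arm is placed cis to the chain.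

Step 5
Reactants: 6 (3S,6Z)-3,9-bis(TBSO)-3,7-dimethylnona-1,6-diene
Product: 7 (3S,6S,7R)-3,9-bis(TBSO)-6,7-epoxy-3,7-dimethylnon-1-ene
Conditions: L-fructose-derived Shi ketone (30 mol%), Oxone (2KHSO5·KHSO4·K2SO4), K2CO3, Bu4NHSO4, MeCN–CH2(OMe)2–aq. Na2B4O7 buffer, 0 °C
Reagents that add atoms: potassium peroxymonosulfate, [K+].[O-]S(=O)(=O)OO
Why: Shi epoxidation: the chiral dioxirane attacks the only electron-rich alkene through the spiro transition state, the L-series catalyst being chosen to give the (6S,7R)-epoxide (catalyst control; the cis relation of the two chains follows from the Z-alkene).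

Step 6
Reactants: 7 (3S,6S,7R)-3,9-bis(TBSO)-6,7-epoxy-3,7-dimethylnon-1-ene
Product: 9 (3RS,4S,5R)-5-[2-(TBSO)ethyl]-4-[(3S)-3-(TBSO)-3-methylpent-4-enyl]-3,5-dimethyloxolan-2-one, via hydroxy acid 8 (not isolated)
Conditions: EtCO2H, LiN(i-Pr)2 (2 equiv per acid), THF–DMPU, 0 °C; then 7, 45 °C; then AcOH, PhMe, 60 °C
Reagents that add atoms: propanoic acid, CCC(=O)O
Why: Epoxide opening by a carboxylic acid dianion and lactonisation: SN2 attack at the less substituted epoxide carbon inverts it, which fixes the ring CH centre anti to the retained C–O bond of the fully substituted carbon, and the γ-hydroxy acid closes to the lactone (the α-centre is left as a mixture and is erased in the next step).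

Step 7
Reactants: 9 (3RS,4S,5R)-5-[2-(TBSO)ethyl]-4-[(3S)-3-(TBSO)-3-methylpent-4-enyl]-3,5-dimethyloxolan-2-one
Product: 10 (3S,4S,5R)-5-[2-(TBSO)ethyl]-4-[(3S)-3-(TBSO)-3-methylpent-4-enyl]-3,5-dimethyl-3-(4-methylpent-3-enyl)oxolan-2-one
Conditions: LiN(i-Pr)2, THF, −78 °C; then 5-bromo-2-methylpent-2-ene, DMPU, −78 to −20 °C
Reagents that add atoms: 5-bromo-2-methylpent-2-ene, CC(C)=CCCBr
Why: Enolate alkylation: the lactone enolate should be alkylated on the face opposite the neighbouring β-side chain, which creates the quaternary centre with methyl cis and homoprenyl trans to that chain.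

Step 8
Reactants: 10 (3S,4S,5R)-5-[2-(TBSO)ethyl]-4-[(3S)-3-(TBSO)-3-methylpent-4-enyl]-3,5-dimethyl-3-(4-methylpent-3-enyl)oxolan-2-one
Product: 11 (3S,4S,5R)-4-[(3S)-3-(TBSO)-3-methylpent-4-enyl]-5-(2-hydroxyethyl)-3,5-dimethyl-3-(4-methylpent-3-enyl)oxolan-2-one
Conditions: HF·pyridine, pyridine, THF, 0 °C
Reagents that add atoms: none
Why: Selective desilylation: buffered HF·pyridine cleaves the unhindered primary silyl ether far faster than the tertiary one.

Step 9
Reactants: 11 (3S,4S,5R)-4-[(3S)-3-(TBSO)-3-methylpent-4-enyl]-5-(2-hydroxyethyl)-3,5-dimethyl-3-(4-methylpent-3-enyl)oxolan-2-one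
Product: 12 (3S,4S,5R)-4-[(3S)-3-(TBSO)-3-methylpent-4-enyl]-5-(2-iodoethyl)-3,5-dimethyl-3-(4-methylpent-3-enyl)oxolan-2-one
Conditions: PPh3, I2, imidazole, CH2Cl2, 0 °C to rt
Reagents that add atoms: iodine, II
Why: Appel-type iodination (PPh3, I2, imidazole) replaces the primary hydroxyl by iodide through SN2 at the unhindered carbon, leaving lactone, tertiary silyl ether and alkenes untouched.

Step 10
Reactants: 12 (3S,4S,5R)-4-[(3S)-3-(TBSO)-3-methylpent-4-enyl]-5-(2-iodoethyl)-3,5-dimethyl-3-(4-methylpent-3-enyl)oxolan-2-one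
Product: 14 (2S,3S,4R)-3-[(3S)-3-(TBSO)-3-methylpent-4-enyl]-4-hydroxy-2,4-dimethyl-2-(4-methylpent-3-enyl)cyclohexan-1-one, via bridged hemiketal 13 (not isolated)
Conditions: SmI2 (2.5 equiv), tris(dibenzoylmethanato)iron (2 mol%), THF, −30 °C to rt; aq. NaHCO3 work-up
Reagents that add atoms: none
Why: Samarium diiodide reduces the primary C–I bond in two single-electron steps (sped up by the trivalent iron catalyst) to an alkylsamarium species, whose CH2 carbon adds to the lactone carbonyl carbon (the later CHBr carbon); the bridged samarium hemiketalate then collapses with C–O cleavage to the 4-hydroxy ketone on work-up. The closest known reaction type is the samarium-mediated intramolecular nucleophilic acyl substitution (intramolecular Barbier reaction) of iodoalkyl esters and lactones. The new C–C bond closes the transient oxolane ring of the oxabicyclo[2.2.1]heptane by 5-exo-trig attack and thereby the cyclohexane, whose closure is 6-exo-trig on the exocyclic C=O. No stereocentre is formed (the new ketone carbon is trigonal), and the carbinol carbon, the ring CH and the quaternary carbon are carried over unchanged because none of them is α to the ketone with a hydrogen. The step needs chemoselective reduction of the iodide beside lactone and alkenes and a single addition to the carbonyl; the low reduction potential of the alkyl iodide, the five-membered intramolecular delivery and the hemiketalate, which masks the ketone until work-up, secure this.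

Step 11
Reactants: 14 (2S,3S,4R)-3-[(3S)-3-(TBSO)-3-methylpent-4-enyl]-4-hydroxy-2,4-dimethyl-2-(4-methylpent-3-enyl)cyclohexan-1-one
Product: 16 (1R,2S,3S)-4,4-dibromo-2-[(3S)-3-(TBSO)-3-methylpent-4-enyl]-1,3-dimethyl-3-(4-methylpent-3-enyl)cyclohexan-1-ol, via silyl hydrazone 15 (not isolated)
Conditions: (t-BuMe2SiNH)2, Sc(OTf)3 (0.01 mol%), CHCl3, 55 °C; then CuBr2, Et3N, MeOH, 0 °C to rt
Reagents that add atoms: copper dibromide, Br[Cu]Br
Why: Hydrazone-to-gem-dihalide oxidation: the N-silyl hydrazone formed in the flask is oxidised by copper dibromide through the diazoalkane to the gem-dibromide, the quaternary neighbour leaving only one side for competing loss of HBr.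

Step 12
Reactants: 16 (1R,2S,3S)-4,4-dibromo-2-[(3S)-3-(TBSO)-3-methylpent-4-enyl]-1,3-dimethyl-3-(4-methylpent-3-enyl)cyclohexan-1-ol
Product: 17 (1R,2S,3S,4S)-4-bromo-2-[(3S)-3-(TBSO)-3-methylpent-4-enyl]-1,3-dimethyl-3-(4-methylpent-3-enyl)cyclohexan-1-ol
Conditions: Bu3SnH (1.05 equiv), PhSeSePh (5 mol%), Et3B, air, PhMe, −78 °C
Reagents that add atoms: none
Why: Radical mono-reduction of a gem-dibromide with tin hydride: the α-bromo cyclohexyl radical should accept hydrogen axially, anti to the axial methyl on the neighbouring quaternary carbon in the chair with the side chain equatorial, so bromine stays equatorial and cis to that methyl (substrate control), while the selenol made in the flask delivers hydrogen faster than the radical can add to the homoprenyl alkene.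

Step 13
Reactants: 17 (1R,2S,3S,4S)-4-bromo-2-[(3S)-3-(TBSO)-3-methylpent-4-enyl]-1,3-dimethyl-3-(4-methylpent-3-enyl)cyclohexan-1-ol
Product: 18 (1R,2S,3S,4S)-4-bromo-2-[(3S)-3-hydroxy-3-methylpent-4-enyl]-1,3-dimethyl-3-(4-methylpent-3-enyl)cyclohexan-1-ol
Conditions: HF·pyridine, THF, 0 °C to rt
Reagents that add atoms: none
Why: Desilylation: HF·pyridine removes the tertiary silyl ether, and the equatorial secondary bromide and the two tertiary alcohols should survive these mildly acidic, non-basic conditions.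

Compound list
1 | (S)-(+)-linalool, (3S)-3,7-dimethylocta-1,6-dien-3-ol | C=C[C@@](C)(O)CCC=C(C)C | starting material
2 | (3S)-3-(TBSO)-3,7-dimethylocta-1,6-diene | C=C[C@@](C)(O[Si](C)(C)C(C)(C)C)CCC=C(C)C | intermediate
3 | secondary ozonide, 3-[(3S)-3-(TBSO)-3-methylpent-4-enyl]-5,5-dimethyl-1,2,4-trioxolane (mixture at the ring carbon) | C=C[C@@](C)(O[Si](C)(C)C(C)(C)C)CCC1OOC(C)(C)O1 | intermediate
4 | (4S)-4-(TBSO)-4-methylhex-5-enal | C=C[C@@](C)(O[Si](C)(C)C(C)(C)C)CCC=O | intermediate
5 | (3S,6Z)-3-(TBSO)-7-iodo-3-methylocta-1,6-diene | C=C[C@@](C)(O[Si](C)(C)C(C)(C)C)CC/C=C(/C)I | intermediate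
6 | (3S,6Z)-3,9-bis(TBSO)-3,7-dimethylnona-1,6-diene | C=C[C@@](C)(O[Si](C)(C)C(C)(C)C)CC/C=C(/C)CCO[Si](C)(C)C(C)(C)C | intermediate
7 | (3S,6S,7R)-3,9-bis(TBSO)-6,7-epoxy-3,7-dimethylnon-1-ene | C=C[C@@](C)(O[Si](C)(C)C(C)(C)C)CC[C@@H]1O[C@]1(C)CCO[Si](C)(C)C(C)(C)C | intermediate
8 | (2RS,3S,4R)-6-(TBSO)-3-[(3S)-3-(TBSO)-3-methylpent-4-enyl]-4-hydroxy-2,4-dimethylhexanoic acid | C=C[C@@](C)(O[Si](C)(C)C(C)(C)C)CC[C@@H](C(C)C(=O)O)[C@](C)(O)CCO[Si](C)(C)C(C)(C)C | intermediate
9 | (3RS,4S,5R)-5-[2-(TBSO)ethyl]-4-[(3S)-3-(TBSO)-3-methylpent-4-enyl]-3,5-dimethyloxolan-2-one | C=C[C@@](C)(O[Si](C)(C)C(C)(C)C)CC[C@H]1C(C)C(=O)O[C@]1(C)CCO[Si](C)(C)C(C)(C)C | intermediate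
10 | (3S,4S,5R)-5-[2-(TBSO)ethyl]-4-[(3S)-3-(TBSO)-3-methylpent-4-enyl]-3,5-dimethyl-3-(4-methylpent-3-enyl)oxolan-2-one | C=C[C@@](C)(O[Si](C)(C)C(C)(C)C)CC[C@H]1[C@](C)(CCC=C(C)C)C(=O)O[C@]1(C)CCO[Si](C)(C)C(C)(C)C | intermediate
11 | (3S,4S,5R)-4-[(3S)-3-(TBSO)-3-methylpent-4-enyl]-5-(2-hydroxyethyl)-3,5-dimethyl-3-(4-methylpent-3-enyl)oxolan-2-one | C=C[C@@](C)(O[Si](C)(C)C(C)(C)C)CC[C@H]1[C@](C)(CCC=C(C)C)C(=O)O[C@]1(C)CCO | intermediate
12 | (3S,4S,5R)-4-[(3S)-3-(TBSO)-3-methylpent-4-enyl]-5-(2-iodoethyl)-3,5-dimethyl-3-(4-methylpent-3-enyl)oxolan-2-one | C=C[C@@](C)(O[Si](C)(C)C(C)(C)C)CC[C@H]1[C@](C)(CCC=C(C)C)C(=O)O[C@]1(C)CCI | intermediate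
13 | bridged hemiketal, the 7-oxabicyclo[2.2.1]heptan-1-ol in which the tertiary oxygen of 14 is bonded to its ketone carbon (formed as the samarium alkoxide) | C=C[C@@](C)(O[Si](C)(C)C(C)(C)C)CC[C@H]1[C@](C)(CCC=C(C)C)[C@]2(O)CC[C@@]1(C)O2 | intermediate
14 | (2S,3S,4R)-3-[(3S)-3-(TBSO)-3-methylpent-4-enyl]-4-hydroxy-2,4-dimethyl-2-(4-methylpent-3-enyl)cyclohexan-1-one | C=C[C@@](C)(O[Si](C)(C)C(C)(C)C)CC[C@H]1[C@](C)(CCC=C(C)C)C(=O)CC[C@@]1(C)O | intermediate
15 | N-(tert-butyldimethylsilyl)hydrazone of 14 | C=C[C@@](C)(O[Si](C)(C)C(C)(C)C)CC[C@H]1[C@](C)(CCC=C(C)C)C(=NN[Si](C)(C)C(C)(C)C)CC[C@@]1(C)O | intermediate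
16 | (1R,2S,3S)-4,4-dibromo-2-[(3S)-3-(TBSO)-3-methylpent-4-enyl]-1,3-dimethyl-3-(4-methylpent-3-enyl)cyclohexan-1-ol | C=C[C@@](C)(O[Si](C)(C)C(C)(C)C)CC[C@H]1[C@](C)(CCC=C(C)C)C(Br)(Br)CC[C@@]1(C)O | intermediate
17 | (1R,2S,3S,4S)-4-bromo-2-[(3S)-3-(TBSO)-3-methylpent-4-enyl]-1,3-dimethyl-3-(4-methylpent-3-enyl)cyclohexan-1-ol | C=C[C@@](C)(O[Si](C)(C)C(C)(C)C)CC[C@H]1[C@](C)(CCC=C(C)C)[C@@H](Br)CC[C@@]1(C)O | intermediate
18 | (1R,2S,3S,4S)-4-bromo-2-[(3S)-3-hydroxy-3-methylpent-4-enyl]-1,3-dimethyl-3-(4-methylpent-3-enyl)cyclohexan-1-ol | C=C[C@@](C)(O)CC[C@H]1[C@](C)(CCC=C(C)C)[C@@H](Br)CC[C@@]1(C)O | target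

Total step count: 13. Longest linear sequence: 13 steps (1 to 18).

Steps most likely to fail

Step 11. Loss of HBr from the bromo-diazonium or bromo-carbocation stage to a vinyl bromide, and electrophilic bromination of the trisubstituted alkene, may outrun the second C–Br bond formation at the hindered carbon. The fallback sets out from 14. Reduction with LiBH(s-Bu)3 in THF at −78 °C from the equatorial direction should give the axial secondary alcohol F1. Triflation of the secondary hydroxyl only (Tf2O, pyridine, CH2Cl2, −40 °C) gives the triflate F2. Displacement with Bu4NBr in toluene with inversion comes back to the route at 17, so step 12 is not needed.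

Step 12. Hydrogen-atom transfer to the α-bromo radical may show poor facial selectivity, the radical may add to the homoprenyl alkene, or the product may lose its second bromine. The fallback sets out from 16. Bromine–magnesium exchange with excess i-PrMgCl·LiCl in THF at −78 °C, expected at the more strained axial bromine, gives the magnesium carbenoid F3. Protonation at −78 °C with t-BuOH with retention comes back to the route at 17 by a polar pathway without a radical.

Step 6. Deprotonation next to the epoxide by the amide base (isomerisation to an allylic alcohol) and slow SN2 opening at the hindered secondary carbon may dominate. The fallback sets out from 7. Sodium dimethyl methylmalonate (NaH, dimethyl methylmalonate, THF–DMPU, 65 °C), a softer and less basic nucleophile, opens the epoxide at the same carbon with inversion, and the alkoxide closes onto one ester to give the methoxycarbonyl lactone F4. Krapcho dealkoxycarbonylation (LiCl, wet DMSO, 140 °C) comes back to the route at 9.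

Further compounds
F1 | step 11 | (1R,2S,3S,4R)-2-[(3S)-3-(TBSO)-3-methylpent-4-enyl]-1,3-dimethyl-3-(4-methylpent-3-enyl)cyclohexane-1,4-diol (axial secondary hydroxyl at C4) | C=C[C@@](C)(O[Si](C)(C)C(C)(C)C)CC[C@H]1[C@](C)(CCC=C(C)C)[C@H](O)CC[C@@]1(C)O
F2 | step 11 | C4 trifluoromethanesulfonate of F1 | C=C[C@@](C)(O[Si](C)(C)C(C)(C)C)CC[C@H]1[C@](C)(CCC=C(C)C)[C@H](OS(=O)(=O)C(F)(F)F)CC[C@@]1(C)O
F3 | step 12 | magnesium carbenoid, 4-bromo-4-(chloromagnesio) analogue of 16 | C=C[C@@](C)(O[Si](C)(C)C(C)(C)C)CC[C@H]1[C@](C)(CCC=C(C)C)C(Br)([Mg]Cl)CC[C@@]1(C)O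
F4 | step 6 | methyl (3RS,4S,5R)-5-[2-(TBSO)ethyl]-4-[(3S)-3-(TBSO)-3-methylpent-4-enyl]-3,5-dimethyl-2-oxooxolane-3-carboxylate | C=C[C@@](C)(O[Si](C)(C)C(C)(C)C)CC[C@H]1C(C)(C(=O)OC)C(=O)O[C@]1(C)CCO[Si](C)(C)C(C)(C)C
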